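**Plan**
- Retrosynthesis: the C9 tiglate is removed (acylation, enolate hydroxylation) and the C8 ketone is taken back to the alcohol; then C7–C8 and C5–C10 are cut together, which opens rings B and A to an acyclic tertiary oxalate / enal / prenyl chain.
- Enabling feature: C8 is a carbonyl carbon whose β-carbon is the ring-fusion carbon C10 (an enal C8–C9=C10 accepts a radical at C10), C5 is a quaternary carbon shared by rings A and B (a tertiary radical site), and the isopropenyl group on C7 next to C8–O is the retron of a carbonyl-ene reaction of a prenyl group.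
- Forward order: Evans aldol (C3–C4), MeMgBr (C5–C14), prenylbarium (C5–C6) and cross-metathesis (C9=C10) build the chain; one flask then closes ring A (radical, C5–C10) and ring B (ene, C7–C8); oxidation, C9 hydroxylation and tigloylation finish.
- Stereochemistry: C3 and C4 come from the oxazolidinone auxiliary; C5 and C10 from the chair transition state of the radical closure under C3/C4 control; C7 from the chair ene transition state; C9 from attack on the enolate face anti to the axial C14 methyl.

Key step: step 8

Remark: eremophilane numbering is used throughout (C1–C10 ring carbons, C11–C13 isopropenyl, C14 methyl on C5, C15 methyl on C4); compounds 7–11 are carried as C5 epimer mixtures because C5 becomes a planar radical in step 8.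

**Step 1**
Reactants: 1 (S)-4-benzyl-3-propionyloxazolidin-2-one; 2 pent-4-enal
Product: 4 (4S)-4-benzyl-3-[(2S,3R)-3-hydroxy-2-methylhept-6-enoyl]oxazolidin-2-one, via Z-boron enolate 3 (not isolated)
Conditions: Bu2BOTf, iPr2NEt, CH2Cl2, 0 °C; then 2, −78 → 0 °C; pH 7 buffer, MeOH, H2O2
Reagents that add atoms: none
Why: Evans boron aldol reaction; the Z-enolate reacts through a Zimmerman–Traxler chair on the face away from the benzyl group, which should give the 2S,3R syn adduct (the C4 methyl and C3 oxygen of the target).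

**Step 2**
Reactants: 4 (4S)-4-benzyl-3-[(2S,3R)-3-hydroxy-2-methylhept-6-enoyl]oxazolidin-2-one
Product: 5 (2S,3R)-3-hydroxy-N-methoxy-N,2-dimethylhept-6-enamide
Conditions: MeNH(OMe)·HCl, AlMe3, THF, 0 → 23 °C
Reagents that add atoms: N,O-dimethylhydroxylamine hydrochloride, CNOC.Cl
Why: aluminium-amide transamidation of the N-acyloxazolidinone to the Weinreb amide, assisted by the free β-hydroxyl and without epimerization of the α-centre.

**Step 3**
Reactants: 5 (2S,3R)-3-hydroxy-N-methoxy-N,2-dimethylhept-6-enamide
Product: 6 (3S,4R)-4-hydroxy-3-methyloct-7-en-2-one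
Conditions: MeMgBr (3 equiv), THF, 0 °C; aq NH4Cl
Reagents that add atoms: methylmagnesium bromide, C[Mg]Br
Why: Weinreb ketone synthesis; the chelated tetrahedral intermediate should stop the addition at the methyl ketone (the new methyl is C14).

**Step 4**
Reactants: 6 (3S,4R)-4-hydroxy-3-methyloct-7-en-2-one
Product: 7 (5R,6S,7RS)-6,7,10-trimethylundeca-1,9-diene-5,7-diol
Conditions: prenyl chloride, activated Ba (from BaI2 and LiC12H10, lithium biphenylide), THF, −78 °C; then 6, −78 °C; aq NH4Cl
Reagents that add atoms: 1-chloro-3-methylbut-2-ene (prenyl chloride), ClCC=C(C)C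
Why: allylbarium addition to a ketone, which unlike the magnesium or zinc reagents should bond through the α-carbon and give the linear prenyl carbinol; the configuration of the new C5 centre is immaterial.

**Step 5**
Reactants: 7 (5R,6S,7RS)-6,7,10-trimethylundeca-1,9-diene-5,7-diol
Product: 8 (5R,6S,7RS)-7-hydroxy-6,7,10-trimethylundeca-1,9-dien-5-yl 3-methylbut-2-enoate
Conditions: 3-methylbut-2-enoyl chloride, pyridine, DMAP (cat.), CH2Cl2, −20 → 0 °C
Reagents that add atoms: 3-methylbut-2-enoyl chloride, CC(C)=CC(Cl)=O
Why: acylation should select the secondary C3 hydroxyl over the hindered tertiary C5 hydroxyl, installing the senecioate early.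

**Step 6**
Reactants: 8 (5R,6S,7RS)-7-hydroxy-6,7,10-trimethylundeca-1,9-dien-5-yl 3-methylbut-2-enoate
Product: 9 (2E,6R,7S,8RS)-8-hydroxy-7,8,11-trimethyl-1-oxododeca-2,10-dien-6-yl 3-methylbut-2-enoate
Conditions: crotonaldehyde (5 equiv), second-generation Grubbs catalyst (5 mol%), CH2Cl2, 40 °C
Reagents that add atoms: (E)-but-2-enal, C/C=C/C=O
Why: olefin cross-metathesis; the terminal alkene should react much faster than the trisubstituted prenyl and senecioate double bonds and give the E-enal (C8–C9=C10).

**Step 7**
Reactants: 9 (2E,6R,7S,8RS)-8-hydroxy-7,8,11-trimethyl-1-oxododeca-2,10-dien-6-yl 3-methylbut-2-enoate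
Product: 11 tert-alkyl N-phthalimidoyl oxalate of 9, via chlorooxalate 10 (not isolated)
Conditions: (COCl)2, 2,6-lutidine, Et2O, −20 → 0 °C; evaporation; N-hydroxyphthalimide, Et3N, THF, 0 °C
Reagents that add atoms: oxalyl chloride, ClC(=O)C(Cl)=O; N-hydroxyphthalimide, ON1C(=O)c2ccccc2C1=O
Why: acylation of the tertiary alcohol by oxalyl chloride followed by active-ester formation gives the redox-active oxalate used for deoxygenative generation of tertiary radicals.

**Step 8**
Reactants: 11 tert-alkyl N-phthalimidoyl oxalate of 9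
Product: 13 8β-hydroxy-10αH-eremophil-11-en-3α-yl 3-methylbut-2-enoate, via ring-A aldehyde 12 (not isolated)
Conditions: [Ru(bpy)3](PF6)2 (1 mol%), Hantzsch ester (2 equiv), degassed CH2Cl2, blue LEDs, 23 °C; then same flask, −78 °C, Me2AlCl (6 equiv), −78 → −20 °C
Reagents that add atoms: none
Why: Proposed new method: single-electron reduction of the oxalate by the photoreduced ruthenium catalyst releases two CO2 and the tertiary C5 radical, which adds 6-exo-trig to C10 of the enal (ring A) and then takes a hydrogen atom from the Hantzsch ester to give aldehyde 12; Me2AlCl added to the same flask then drives an intramolecular carbonyl-ene reaction in which C7 of the prenyl group bonds to C8 while a methyl hydrogen moves to oxygen (ring B, six-membered chair, isopropenyl formed). The closest known reaction types are the deoxygenative radical conjugate addition of tert-alkyl N-phthalimidoyl oxalates and the Lewis-acid cyclization of citronellal to isopulegol; only their union in one flask is new. Ring A should close through a chair with the C3 ester, the C4 methyl and the enal chain equatorial and the smaller C5 substituent (methyl) axial, which sets C5 and C10 (trans junction) under control of C3 and C4; ring B should close through a chair fused trans to ring A with the new isopropenyl group equatorial at C7, and the C8 configuration is erased in step 9. The step needs the adduct radical at C9 to be reduced before it attacks the prenyl double bond, which excess Hantzsch ester and the trans-diequatorial geometry (a trans-fused five-membered ring would be required) should secure, and it needs ene closure instead of chloride-trapped Prins closure, which Me2AlCl as a proton scavenger should secure.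

**Step 9**
Reactants: 13 8β-hydroxy-10αH-eremophil-11-en-3α-yl 3-methylbut-2-enoate
Product: 14 8-oxo-10αH-eremophil-11-en-3α-yl 3-methylbut-2-enoate
Conditions: Dess–Martin periodinane, NaHCO3, CH2Cl2, 0 → 23 °C
Reagents that add atoms: none
Why: Dess–Martin oxidation under buffered, non-enolizing conditions should give the β,γ-unsaturated ketone without moving the isopropenyl double bond into conjugation.

**Step 10**
Reactants: 14 8-oxo-10αH-eremophil-11-en-3α-yl 3-methylbut-2-enoate
Product: 16 9α-hydroxy-8-oxo-10αH-eremophil-11-en-3α-yl 3-methylbut-2-enoate, via sodium enolate 15 (not isolated)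
Conditions: NaN(SiMe3)2 (1.05 equiv), THF, −78 °C; then 3-phenyl-2-(phenylsulfonyl)oxaziridine, −78 °C; aq NH4Cl
Reagents that add atoms: 3-phenyl-2-(phenylsulfonyl)oxaziridine (Davis reagent), O=S(=O)(c1ccccc1)N1OC1c1ccccc1
Why: kinetic deprotonation by a bulky amide should take the less hindered C9 methylene proton, and Davis enolate hydroxylation should occur on the α face, anti to the axial C14 methyl that is syn-axial to the β face of C9, giving the equatorial 9α-hydroxyl.

**Step 11**
Reactants: 16 9α-hydroxy-8-oxo-10αH-eremophil-11-en-3α-yl 3-methylbut-2-enoate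
Product: 17 CNP0164025.1, 3α-(3-methylbut-2-enoyloxy)-9α-[(E)-2-methylbut-2-enoyloxy]-10αH-eremophil-11-en-8-one (3R,4R,5R,7S,9S,10R)
Conditions: (E)-2-methylbut-2-enoyl chloride, pyridine, DMAP, CH2Cl2, 0 → 23 °C
Reagents that add atoms: (E)-2-methylbut-2-enoyl chloride (tigloyl chloride), C/C=C(\C)C(Cl)=O
Why: DMAP-catalysed acylation of the secondary α-ketol hydroxyl under weakly basic conditions should install the tiglate with its E geometry and leave C7 and C9 untouched.

**Compound list**
1 | (S)-4-benzyl-3-propionyloxazolidin-2-one | CCC(=O)N1[C@@H](Cc2ccccc2)COC1=O | starting material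
2 | pent-4-enal | C=CCCC=O | starting material
3 | Z-dibutylboron enolate of 1 | C/C=C(\OB(CCCC)CCCC)N1[C@@H](Cc2ccccc2)COC1=O | intermediate
4 | (4S)-4-benzyl-3-[(2S,3R)-3-hydroxy-2-methylhept-6-enoyl]oxazolidin-2-one | C=CCC[C@@H](O)[C@H](C)C(=O)N1[C@@H](Cc2ccccc2)COC1=O | intermediate
5 | (2S,3R)-3-hydroxy-N-methoxy-N,2-dimethylhept-6-enamide | C=CCC[C@@H](O)[C@H](C)C(=O)N(C)OC | intermediate
6 | (3S,4R)-4-hydroxy-3-methyloct-7-en-2-one | C=CCC[C@@H](O)[C@H](C)C(C)=O | intermediate
7 | (5R,6S,7RS)-6,7,10-trimethylundeca-1,9-diene-5,7-diol | C=CCC[C@@H](O)[C@H](C)C(C)(O)CC=C(C)C | intermediate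
8 | (5R,6S,7RS)-7-hydroxy-6,7,10-trimethylundeca-1,9-dien-5-yl 3-methylbut-2-enoate | C=CCC[C@@H](OC(=O)C=C(C)C)[C@H](C)C(C)(O)CC=C(C)C | intermediate
9 | (2E,6R,7S,8RS)-8-hydroxy-7,8,11-trimethyl-1-oxododeca-2,10-dien-6-yl 3-methylbut-2-enoate | O=C/C=C/CC[C@@H](OC(=O)C=C(C)C)[C@H](C)C(C)(O)CC=C(C)C | intermediate
10 | chlorooxalate of 9 (tertiary O–CO–COCl) | O=C/C=C/CC[C@@H](OC(=O)C=C(C)C)[C@H](C)C(C)(CC=C(C)C)OC(=O)C(Cl)=O | intermediate
11 | tert-alkyl N-phthalimidoyl oxalate of 9 | O=C/C=C/CC[C@@H](OC(=O)C=C(C)C)[C@H](C)C(C)(CC=C(C)C)OC(=O)C(=O)ON1C(=O)c2ccccc2C1=O | intermediate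
12 | (1R,2R,3S,4S)-2,3-dimethyl-3-(3-methylbut-2-en-1-yl)-4-(2-oxoethyl)cyclohexyl 3-methylbut-2-enoate (ring-A aldehyde) | CC(C)=CC[C@]1(C)[C@@H](C)[C@H](OC(=O)C=C(C)C)CC[C@H]1CC=O | intermediate
13 | 8β-hydroxy-10αH-eremophil-11-en-3α-yl 3-methylbut-2-enoate | C=C(C)[C@@H]1C[C@]2(C)[C@@H](C)[C@H](OC(=O)C=C(C)C)CC[C@H]2C[C@H]1O | intermediate
14 | 8-oxo-10αH-eremophil-11-en-3α-yl 3-methylbut-2-enoate | C=C(C)[C@@H]1C[C@]2(C)[C@@H](C)[C@H](OC(=O)C=C(C)C)CC[C@H]2CC1=O | intermediate
15 | sodium C8–C9 enolate of 14 | C=C(C)[C@@H]1C[C@]2(C)[C@@H](C)[C@H](OC(=O)C=C(C)C)CC[C@H]2C=C1O[Na] | intermediate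
16 | 9α-hydroxy-8-oxo-10αH-eremophil-11-en-3α-yl 3-methylbut-2-enoate | C=C(C)[C@@H]1C[C@]2(C)[C@@H](C)[C@H](OC(=O)C=C(C)C)CC[C@H]2[C@H](O)C1=O | intermediate
17 | CNP0164025.1, 3α-senecioyloxy-9α-tigloyloxy-10αH-eremophil-11-en-8-one | C=C(C)[C@@H]1C[C@]2(C)[C@@H](C)[C@H](OC(=O)C=C(C)C)CC[C@H]2[C@H](OC(=O)/C(C)=C/C)C1=O | target

Total step count: 11. Longest linear sequence: 11 steps.

**Steps most likely to fail**

1. Step 8. The adduct radical at C9 may attack the prenyl double bond before hydrogen transfer, facial discrimination at the planar C5 radical (methyl against prenylmethyl) may be low, and the photoredox by-products may deactivate the Lewis acid. Fallback, from 9 back to 13: the two ring closures are run as separate operations with electron-transfer termination instead of hydrogen-atom termination. Alcohol 9 is acylated with methyl chlorooxoacetate (pyridine, DMAP) to the methyl oxalate F1, and one equivalent of CsOH in THF/water gives the cesium oxalate F2. Ir[dF(CF3)ppy]2(dtbbpy)PF6 (1 mol%), DME/DMF, water, blue LEDs, 60 °C should then give the C5 radical, ring closure, reduction of the adduct radical to the enolate by the reduced photocatalyst and protonation, so that aldehyde 12 is isolated and purified (the C5 epimers can be separated here). Me2AlCl in CH2Cl2 at −78 °C then closes ring B to 13.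

2. Step 10. Deprotonation may occur at the allylic, doubly activated C7–H instead of C9, which would give the wrong hydroxylation site or move the double bond into conjugation. Fallback, from 12 back to 16: the oxygen is introduced at the aldehyde stage, where only C9 can enolize. Aldehyde 12 (isolated as in the first fallback) is α-oxyaminated with TEMPO, CuCl2 (cat.) and the enantiomer of 5-benzyl-2,2,3-trimethylimidazolidin-4-one trifluoroacetate that delivers the 9S configuration, in air, to give the α-(2,2,6,6-tetramethylpiperidin-1-yloxy) aldehyde F3. Me2AlCl closes ring B to the alcohol F4, Dess–Martin oxidation gives the ketone F5, and Zn/AcOH cleaves the N–O bond to give 16.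

3. Step 4. The prenyl reagent may add through its γ-carbon (giving the 1,1-dimethylallyl carbinol), or the metal aldolate may undergo retro-aldol cleavage. Fallback, from 6 back to 7: the C6–C7 bond is formed instead of the C5–C6 bond. Ketone 6 is treated with dimethylsulfonium methylide (Me3SI, n-BuLi, THF, −10 °C) to give the 1,1-disubstituted epoxide F6, which is opened at its CH2 terminus by (2-methylprop-1-enyl)magnesium bromide with CuI (cat.) to give 7.

**Further compounds**
F1 | step 8 | methyl oxalate of 9 | O=C/C=C/CC[C@@H](OC(=O)C=C(C)C)[C@H](C)C(C)(CC=C(C)C)OC(=O)C(=O)OC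
F2 | step 8 | cesium oxalate of 9 | O=C/C=C/CC[C@@H](OC(=O)C=C(C)C)[C@H](C)C(C)(CC=C(C)C)OC(=O)C(=O)[O-].[Cs+]
F3 | step 10 | 9-(2,2,6,6-tetramethylpiperidin-1-yloxy) derivative of aldehyde 12 | CC(C)=CC[C@]1(C)[C@@H](C)[C@H](OC(=O)C=C(C)C)CC[C@H]1[C@H](ON2C(C)(C)CCCC2(C)C)C=O
F4 | step 10 | 8β-hydroxy-9α-(2,2,6,6-tetramethylpiperidin-1-yloxy)-10αH-eremophil-11-en-3α-yl 3-methylbut-2-enoate | C=C(C)[C@@H]1C[C@]2(C)[C@@H](C)[C@H](OC(=O)C=C(C)C)CC[C@H]2[C@H](ON3C(C)(C)CCCC3(C)C)[C@H]1O
F5 | step 10 | 8-oxo-9α-(2,2,6,6-tetramethylpiperidin-1-yloxy)-10αH-eremophil-11-en-3α-yl 3-methylbut-2-enoate | C=C(C)[C@@H]1C[C@]2(C)[C@@H](C)[C@H](OC(=O)C=C(C)C)CC[C@H]2[C@H](ON3C(C)(C)CCCC3(C)C)C1=O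
F6 | step 4 | (1R,2S)-2-(2-methyloxiran-2-yl)-1-(but-3-enyl)propan-1-ol (epoxide of 6, C5 epimers) | C=CCC[C@@H](O)[C@H](C)C1(C)CO1
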